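Assumption (remark on the chemistry): tert-butoxyethyne is taken as a purchasable reagent, handled as a cold hydrocarbon solution, and the target is isolated as the free sulfonic acid that its structure shows.

## Structural features

Niruriflavone is a flavone: benzo ring A is fused through the C4a–C8a bond to the 4-pyranone ring C, and ring B, a 4-methoxyphenyl group, sits on C2. There is no stereocentre, so no two stereocentres stand next to each other and the whole problem is one of regiochemistry on ring A. That ring carries hydroxyl on C5 (chelated to the C4 carbonyl), the sulfonic acid on C6, hydroxyl on C7, hydrogen on C8 and the ring oxygen O1 on C8a, so sulfur stands between two oxygens. Three points are fragile. The aryl C–S bond sits on an electron-rich ring, open to protodesulfonation in hot acid and, at the sulfinate level, to loss of SO2. C2 of the pyranone is opened by hard nucleophiles and alkali. The methyl ether of ring B must survive while the two hydroxyls of ring A are set free, which excludes boron trihalides from the end game. The real difficulty is to put sulfur on C6 and not on C8, since both carbons of a 5,7-dioxygenated flavone are nucleophilic, and to carry a strong water-soluble acid through the route. The key step uses the C4a=C8a double bond of a 2-aryl-4-pyranone that already holds O1 on C8a. With a ketene grown from an acyl group on C8a this bond is the vinyl part of a vinylketene, and an alkyne with oxygen and sulfur on neighbouring carbons supplies C7 and C6, so the place of sulfur is fixed by bond formation and not by substitution.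

## Logic of the disconnections

20 from 19. The bond cut is the O–C(CH3)3 bond at C7, together with the ion pair of the sulfonate. An acid-labile ether is the only mask on ring A and is orthogonal to the methyl ether of ring B. The gain is that the strong acid appears only in the last operation. The demand is an acidolysis cold and short enough to leave the C6–S bond alone, with the cation leaving as an alkene and not alkylating C8.

19 from 17, through 18. One S–O bond is cut and the S–CH2 bond is restored. The third oxygen on sulfur is added last, to a sulfinate that a sulfone with a β-ester releases by retro-Michael elimination. The gain is a neutral sulfone that can be chromatographed in place of an ionic intermediate. The demand is a base that does not add to C2 and an oxidation of 18 that outruns its re-addition and its loss of SO2, hence one flask.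

17 from 16. The two S=O bonds are cut. Only at the sulfide level is the sulfur-bearing alkyne carbon nucleophilic in the ring-forming step; a sulfonyl alkyne would have the opposite polarity. The demand is oxidation at sulfur without touching the phenol ring or the C2=C3 bond.

16 from 7 and 11. Four bonds are cut: C8–C8a, C5–C6, C7–C8 and C4a–C5. All of ring A except the C4a–C8a bond is removed in one move, which leaves a monocyclic pyranone of 14 carbons and an alkyne of 10. Each substituent of ring A is traced to one atom of the fragments: the C5 hydroxyl to the acyl carbon of 7, sulfur and the C7 oxygen to the alkyne carbons of 11, O1 to the pyranone. The demand is one orientation of the ketene–alkyne cycloaddition and a light source that spares the pyranone and the product.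

7 from 5, through 6. The bond between the acyl carbon and the diazo carbon is cut. This leads back to a carboxylic acid on the pyranone carbon that becomes C8a. The demand is acyl activation that leaves the pyranone carbonyl alone and a diazoalkane safer than diazomethane.

5 from 1 and 2, through 3 and 4. The ring O–C bond of the pyranone is cut, as is the C–C bond between the methyl carbon of 1 and one carbonyl carbon of 2. Both partners are cheap and carry every carbon of ring C, ring B and the future C8a substituent. The demand is acylation at the methyl terminus of 1 and not at its central carbon, and ring closure and ester hydrolysis in acid.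

11 from 8 and 9, through 10. The C(sp)–S bond is cut. This gives an acetylide nucleophile and a sulfur electrophile that already carries the ester handle needed for the later release of the sulfinate. The demand is attack at sulfur faster than attack at the ester carbonyl.

## Other disconnections considered

Alternative 1: The cut is the C4–C4a bond of ring C, with ring A kept whole as a symmetrical aryl ether. In the forward step the (Z)-β-aryloxycinnamic acid A1 would be turned by (CF3CO)2O into its mixed anhydride, which should acylate the arene carbon ortho to the ether oxygen and close the pyranone to give A2.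
- In favour: the aryloxy ring of A1 has a mirror plane through its O-bearing and S-bearing carbons, so the two ortho carbons are the same and the C6/C8 question cannot arise. The carbon to be acylated is ortho and para to isopropoxy groups and only meta to the sulfonate, so it should be reactive.
- Better than the chosen plan: ring closure of β-aryloxyacrylic acids to chromones is established chemistry, so on certainty of mechanism this key step is the better one.
- Equal to the chosen plan: sulfur is fixed at C6 by construction in both.
- Against: the regiochemical problem moves into the arene, because a phenol with a sulfonate ester between two alkoxy groups must itself be made selectively. The end game needs two isopropyl ethers cleaved by a boron trihalide beside the ring B methyl ether, and a neopentyl sulfonate cleaved by a nucleophile at high temperature; the chosen plan needs only CF3CO2H.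
- Step economy: about equal for the flavone core, but the alternative pays extra steps for the arene and for three deprotections.

Alternative 2: The cuts are C5–C6 and C6–C7. α-Lithiated A4 would be acylated first by the ring ester of the pyranone diester A3 and then, as the β-keto sulfonate anion, by the side-chain ester, closing ring A to A5.
- Better than the chosen plan: sulfur arrives at the sulfonate level, so no oxidation is run on an electron-rich ring, and both phenols appear free. On paper the route is also the shorter one.
- In favour: aromatisation drives the second acylation.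
- Against: the CH2 group of A3 lies between an ester and the pyranone and is far more acidic than A4, so proton transfer should come before any acylation, and the enolate so formed deactivates the side-chain ester. A hard carbanion can also add to the pyranone at its oxygen-bearing carbons and open the ring. Nothing in A3 makes the ring ester react before the side-chain ester. A3 needs a synthesis of its own, and the neopentyl group again needs a hot nucleophile.
- Comparison: the chosen key step is neutral and pericyclic and avoids this mismatch of acidities. Its price is the later adjustment of the sulfur oxidation level (steps 5 and 6).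

Alternative 3: The cuts are the C5–O and C7–O bonds. Two equivalents of sodium benzyloxide A8 would displace both fluorides of the difluoroflavone sulfonate A6 to give A7, with no ring closure.
- Better than the chosen plan: displacement of aryl fluoride by alkoxide is thoroughly precedented, and each fluoride is ortho to the sulfonate and ortho or para to the acyl-bearing C4a.
- Equal to the chosen plan: benzyl ethers come off without touching the methyl ether, the same orthogonality as the tert-butyl ether.
- Against: the first benzyloxy group deactivates the ring for the second displacement. Benzyloxide may add to C2 with opening of ring C, or attack sulfur of the sulfonate ester. Hydrogenolysis may reduce the C2=C3 bond. A6 needs a full flavone synthesis from a polyfluoroarene plus a regioselective sulfonation, and the neopentyl ester must still be cleaved.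
- Comparison: the alternative is longer and leaves ring A to be bought, where the chosen plan builds ring A with all four substituents in one step; the chosen plan carries the greater mechanistic risk.

Key step: step 4

## Route

Step 1
Reactants: 1 1-(4-methoxyphenyl)butane-1,3-dione; 2 diethyl oxalate
Product: 5 6-(4-methoxyphenyl)-4-oxo-4H-pyran-2-carboxylic acid, via triketo ester 3 (not isolated), via pyranone ethyl ester 4 (not isolated)
Conditions: NaOEt (2.2 equiv), EtOH, 0 to 60 °C; then conc. HCl–AcOH, reflux
Reagents that add atoms: water, O
Why: Crossed Claisen condensation of the doubly deprotonated diketone at its methyl terminus with the oxalate (the chemistry of the chelidonic acid synthesis) gives 3; hot acid then closes the 4-pyranone by cyclodehydration and hydrolyses the ester in the same operation. Acid and not alkali is used for the hydrolysis because hydroxide opens pyranones at C2, and the aryl methyl ether is inert to HCl.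

Step 2
Reactants: 5 6-(4-methoxyphenyl)-4-oxo-4H-pyran-2-carboxylic acid
Product: 7 2-(2-diazoacetyl)-6-(4-methoxyphenyl)-4H-pyran-4-one, via acid chloride 6 (not isolated)
Conditions: (COCl)2 (1.2 equiv), cat. DMF, CH2Cl2, 0 °C to rt; evaporate; Me3SiCHN2 (hexane solution), MeCN–THF, 0 °C
Reagents that add atoms: (trimethylsilyl)diazomethane, C[Si](C)(C)C=[N+]=[N-]
Why: Chloride formation through the Vilsmeier-type chloroiminium salt is routine for pyranone- and chromone-2-carboxylic acids, and a small excess of (COCl)2 at 0 °C should keep the pyranone carbonyl from being activated. C-Acylation of Me3SiCHN2 followed by loss of Me3SiCl (Arndt–Eistert-type diazo ketone synthesis) gives 7 without diazomethane; 6 has no α-hydrogen, so no ketene can form from it.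

Step 3
Reactants: 8 tert-butoxyethyne; 9 dimethyl 3,3'-dithiodipropionate
Product: 11 methyl 3-[(tert-butoxyethynyl)sulfanyl]propanoate, via lithium tert-butoxyethynide 10 (not isolated)
Conditions: n-BuLi, THF, −78 °C; added to 9 (1.3 equiv), THF, −78 °C; then H2O; Et3N-deactivated silica
Reagents that add atoms: none
Why: Thiophilic substitution of a lithium acetylide on a disulfide (sulfenylation) is the standard route to alkynyl sulfides and is known for lithium alkoxyacetylides. Adding 10 to an excess of 9 at −78 °C keeps the acetylide away from the ester carbonyls, which lithium acetylides attack only at higher temperature, and deactivated silica protects the acid-sensitive ynol ether.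

Step 4
Reactants: 7 2-(2-diazoacetyl)-6-(4-methoxyphenyl)-4H-pyran-4-one; 11 methyl 3-[(tert-butoxyethynyl)sulfanyl]propanoate
Product: 16 methyl 3-{[7-tert-butoxy-5-hydroxy-2-(4-methoxyphenyl)-4-oxo-4H-chromen-6-yl]sulfanyl}propanoate, via pyranonylketene 12 (not isolated), via vinylcyclobutenone 13 (not isolated), via dienylketene 14 (not isolated), via cyclohexadienone 15 (not isolated)
Conditions: hν (365 nm LED, thin-film flow coil), 11 (1.5 equiv), degassed ClCH2CH2Cl, 20 °C; then 70 °C
Reagents that add atoms: none
Why: Proposed new method: irradiation of 7 expels N2 and the pyranonyl group shifts from the acyl carbon to the diazo carbon (Wolff rearrangement, forming C8–C8a), which gives ketene 12 with the C4a=C8a bond of the pyranone as its vinyl partner. The polarised ynol ether 11 then adds to the ketene C=C in a (2+2) cycloaddition, its sulfur-bearing carbon (β to oxygen, the nucleophilic terminus) bonding to the ketene carbonyl carbon (C5–C6) and its oxygen-bearing carbon to the ketene CH (C7–C8), to give the 4-vinylcyclobut-2-enone 13. Reversible four-electron conrotatory opening of 13, by light or in the 70 °C stage, gives dienylketene 14, and ring A is closed by a thermal six-electron disrotatory electrocyclisation of 14 between the ketene carbon and C4a (C4a–C5), a closure matched in polarity because C4a is the nucleophilic α-carbon of the vinylogous ester; enolisation of 15 then gives the chelated C5 phenol. The closest known reaction type is the photochemical Danheiser benzannulation of aryl and heteroaryl diazo ketones with alkoxy- and siloxyalkynes; a pyranone diazo ketone and a thio-substituted ynol ether are both untested in it. No stereocentre remains, since the sp3 centres at C8 of 13 and at C4a of 15 are erased by ring opening and enolisation. The selectivity needed is the orientation of the (2+2), which the stronger π-donation of oxygen over sulfur in 11 should secure; the site of closure is not in question because the only carbon neighbour of C8a in the ring is C4a, the other being O1. Light of 365 nm in a thin channel should keep the tert-butyl ynol ether below its retro-ene temperature, limit secondary photochemistry of the pyranone, and spare the product, whose chelated 5-hydroxyl quenches its excited state and is a poor acyl acceptor for 12.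

Step 5
Reactants: 16 methyl 3-{[7-tert-butoxy-5-hydroxy-2-(4-methoxyphenyl)-4-oxo-4H-chromen-6-yl]sulfanyl}propanoate
Product: 17 methyl 3-{[7-tert-butoxy-5-hydroxy-2-(4-methoxyphenyl)-4-oxo-4H-chromen-6-yl]sulfonyl}propanoate
Conditions: mCPBA (2.3 equiv), CH2Cl2, 0 °C to rt
Reagents that add atoms: 3-chloroperbenzoic acid, OOC(=O)c1cccc(Cl)c1
Why: Stepwise electrophilic oxidation of the sulfide by the peracid (sulfide to sulfoxide to sulfone); sulfur is by far the most nucleophilic site, the C2=C3 bond is electron-poor and the chelated phenol ring is deactivated by the C4 carbonyl. The weak 3-chlorobenzoic acid that forms should not cleave the aryl tert-butyl ether.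

Step 6
Reactants: 17 methyl 3-{[7-tert-butoxy-5-hydroxy-2-(4-methoxyphenyl)-4-oxo-4H-chromen-6-yl]sulfonyl}propanoate
Product: 19 1,8-diazabicyclo[5.4.0]undec-7-enium 7-tert-butoxy-5-hydroxy-2-(4-methoxyphenyl)-4-oxo-4H-chromene-6-sulfonate, via sulfinate salt 18 (not isolated)
Conditions: DBU (2.2 equiv), THF, rt; then 30% aq. H2O2, 0 °C to rt
Reagents that add atoms: 1,8-diazabicyclo[5.4.0]undec-7-ene (DBU), C1CCC2=NCCCN2CC1; hydrogen peroxide, OO
Why: E1cB retro-Michael elimination of a β-sulfonyl ester is an established release of arenesulfinates, and the amidine base, unlike an alkoxide, should not add to C2 of the flavone. H2O2 in the same flask oxidises sulfinate 18 to the sulfonate, which takes it out of the reversible Michael equilibrium and forestalls loss of SO2; 19 would be isolated by reversed-phase chromatography.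

Step 7
Reactants: 19 1,8-diazabicyclo[5.4.0]undec-7-enium 7-tert-butoxy-5-hydroxy-2-(4-methoxyphenyl)-4-oxo-4H-chromene-6-sulfonate
Product: 20 niruriflavone, 5,7-dihydroxy-2-(4-methoxyphenyl)-4-oxo-4H-chromene-6-sulfonic acid
Conditions: CF3CO2H–CH2Cl2 (1:3), 0 °C to rt; evaporate; Amberlite IR-120 (H+ form), MeOH–H2O
Reagents that add atoms: none
Why: Acidolysis of the aryl tert-butyl ether (protonation, loss of the tert-butyl cation as 2-methylpropene) frees the C7 hydroxyl and leaves the aryl methyl ether untouched. The sulfonated polystyrene resin holds back the amidinium ion and releases the free sulfonic acid; low temperature and short contact are chosen against protodesulfonation.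

## Compound list

1 | 1-(4-methoxyphenyl)butane-1,3-dione | COc1ccc(C(=O)CC(C)=O)cc1 | starting material
2 | diethyl oxalate | CCOC(=O)C(=O)OCC | starting material
3 | ethyl 6-(4-methoxyphenyl)-2,4,6-trioxohexanoate | CCOC(=O)C(=O)CC(=O)CC(=O)c1ccc(OC)cc1 | intermediate (not isolated)
4 | ethyl 6-(4-methoxyphenyl)-4-oxo-4H-pyran-2-carboxylate | CCOC(=O)c1cc(=O)cc(-c2ccc(OC)cc2)o1 | intermediate (not isolated)
5 | 6-(4-methoxyphenyl)-4-oxo-4H-pyran-2-carboxylic acid | OC(=O)c1cc(=O)cc(-c2ccc(OC)cc2)o1 | intermediate
6 | 6-(4-methoxyphenyl)-4-oxo-4H-pyran-2-carbonyl chloride | ClC(=O)c1cc(=O)cc(-c2ccc(OC)cc2)o1 | intermediate (not isolated)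
7 | 2-(2-diazoacetyl)-6-(4-methoxyphenyl)-4H-pyran-4-one | COc1ccc(-c2cc(=O)cc(C(=O)C=[N+]=[N-])o2)cc1 | intermediate
8 | tert-butoxyethyne | C#COC(C)(C)C | starting material
9 | dimethyl 3,3'-dithiodipropionate | COC(=O)CCSSCCC(=O)OC | starting material
10 | lithium tert-butoxyethynide | [Li+].[C-]#COC(C)(C)C | intermediate (not isolated)
11 | methyl 3-[(tert-butoxyethynyl)sulfanyl]propanoate | COC(=O)CCSC#COC(C)(C)C | intermediate
12 | 6-(4-methoxyphenyl)-2-(2-oxoethenyl)-4H-pyran-4-one | COc1ccc(-c2cc(=O)cc(C=C=O)o2)cc1 | intermediate (not isolated)
13 | methyl 3-({2-tert-butoxy-3-[6-(4-methoxyphenyl)-4-oxo-4H-pyran-2-yl]-4-oxocyclobut-1-en-1-yl}sulfanyl)propanoate (racemic at the sp3 ring carbon) | COC(=O)CCSC1=C(OC(C)(C)C)C(c2cc(=O)cc(-c3ccc(OC)cc3)o2)C1=O | intermediate (not isolated)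
14 | methyl 3-{[(3E)-3-tert-butoxy-4-[6-(4-methoxyphenyl)-4-oxo-4H-pyran-2-yl]-1-oxobuta-1,3-dien-2-yl]sulfanyl}propanoate (the isomer that can close) | COC(=O)CCSC(=C=O)/C(OC(C)(C)C)=C\c1cc(=O)cc(-c2ccc(OC)cc2)o1 | intermediate (not isolated)
15 | methyl 3-{[7-tert-butoxy-2-(4-methoxyphenyl)-4,5-dioxo-4a,5-dihydro-4H-chromen-6-yl]sulfanyl}propanoate (racemic at C4a) | COC(=O)CCSC1=C(OC(C)(C)C)C=C2OC(c3ccc(OC)cc3)=CC(=O)C2C1=O | intermediate (not isolated)
16 | methyl 3-{[7-tert-butoxy-5-hydroxy-2-(4-methoxyphenyl)-4-oxo-4H-chromen-6-yl]sulfanyl}propanoate | COC(=O)CCSc1c(O)c2c(=O)cc(-c3ccc(OC)cc3)oc2cc1OC(C)(C)C | intermediate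
17 | methyl 3-{[7-tert-butoxy-5-hydroxy-2-(4-methoxyphenyl)-4-oxo-4H-chromen-6-yl]sulfonyl}propanoate | COC(=O)CCS(=O)(=O)c1c(O)c2c(=O)cc(-c3ccc(OC)cc3)oc2cc1OC(C)(C)C | intermediate
18 | 1,8-diazabicyclo[5.4.0]undec-7-enium 7-tert-butoxy-5-hydroxy-2-(4-methoxyphenyl)-4-oxo-4H-chromene-6-sulfinate | [O-]S(=O)c1c(O)c2c(=O)cc(-c3ccc(OC)cc3)oc2cc1OC(C)(C)C.C1CCC2=[NH+]CCCN2CC1 | intermediate (not isolated)
19 | 1,8-diazabicyclo[5.4.0]undec-7-enium 7-tert-butoxy-5-hydroxy-2-(4-methoxyphenyl)-4-oxo-4H-chromene-6-sulfonate | [O-]S(=O)(=O)c1c(O)c2c(=O)cc(-c3ccc(OC)cc3)oc2cc1OC(C)(C)C.C1CCC2=[NH+]CCCN2CC1 | intermediate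
20 | niruriflavone, 5,7-dihydroxy-2-(4-methoxyphenyl)-4-oxo-4H-chromene-6-sulfonic acid | COc1ccc(-c2cc(=O)c3c(O)c(S(=O)(=O)O)c(O)cc3o2)cc1 | target

## Step count and least certain steps

Total: 7 steps. Longest linear sequence: 6 steps (steps 1, 2, 4, 5, 6 and 7, from 1); step 3 is a one-step side branch.

**Step 4 (key step, labelled as a proposed new method).** Four processes could defeat it:
- cycloaddition in the reverse orientation if sulfur donation competes with oxygen donation in 11;
- capture of the photogenerated acyl carbene by the sulfide sulfur, giving an ylide in place of the Wolff shift;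
- secondary photoreaction of the pyranone chromophore, or shielding of the light by the product;
- retro-ene loss of 2-methylpropene from the excess ynol ether in the thermal stage, followed by acylation by the ketene so formed.

Fallback, known chemistry throughout: it sets out from 9, which Zn dust in AcOH reduces to methyl 3-sulfanylpropanoate F1. Purchased 5,7-dihydroxy-4'-methoxyflavone F2 (acacetin) is tert-butylated at its unchelated 7-hydroxyl with tert-butyl 2,2,2-trichloroacetimidate and catalytic BF3·OEt2 to give 7-tert-butoxy-5-hydroxy-2-(4-methoxyphenyl)-4H-chromen-4-one F3. Iodination ortho to the free 5-hydroxyl with benzyltrimethylammonium dichloroiodate and CaCO3 in CH2Cl2–MeOH, a known way to 6-iodo-5-hydroxy-7-alkoxyflavones, should give 7-tert-butoxy-5-hydroxy-6-iodo-2-(4-methoxyphenyl)-4H-chromen-4-one F4. Palladium-catalysed C–S coupling of F4 with F1 (Pd2(dba)3, Xantphos, i-Pr2NEt, dioxane, 90 °C) comes back to the route at 16.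

**Step 3.** Addition of the acetylide to an ester carbonyl, or deprotonation next to the ester with β-elimination of the disulfide, may compete with substitution at sulfur; the ynol ether may also be hydrated during purification. Fallback with reversed polarity at sulfur: it sets out from 10 (made from 8 as in step 3). Elemental sulfur (S8) in THF at −78 to −30 °C inserts into the C–Li bond to give lithium 2-tert-butoxyethyne-1-thiolate F5, which is alkylated on sulfur by methyl 3-bromopropanoate at −30 to 0 °C and comes back at 11. The ester then meets only a soft thiolate.

**Step 2.** The chlorinating agent may activate the pyranone carbonyl oxygen (chloropyrylium formation), HCl may convert the diazo ketone to a chloromethyl ketone, or the diazoalkane may add as a dipole to the electron-poor pyranone double bond during a slow acylation. Fallback without chloride: it sets out from 5, which isobutyl chloroformate and N-methylmorpholine in THF at −15 °C convert into 6-(4-methoxyphenyl)-4-oxo-4H-pyran-2-carboxylic isobutyl carbonic anhydride F6. Acylation of Me3SiCHN2 by F6 in MeCN at 0 °C comes back at 7.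

**Step 6.** The sulfinate may re-add to the acrylate (the elimination is reversible), the electron-rich sulfinate may lose SO2 if it is protonated, or hydroperoxide anion may epoxidise the C2=C3 bond. Fallback that avoids the sulfinate: it sets out from 16, whose retro-Michael cleavage at the sulfide level with KOt-Bu in THF at 0 °C, followed by acidification, gives 7-tert-butoxy-5-hydroxy-2-(4-methoxyphenyl)-6-sulfanyl-4H-chromen-4-one F7. Oxidation of F7 with 30% H2O2 in HCO2H at 0 °C takes the thiol directly to the sulfonic acid, which in the same acid medium should catalyse loss of the tert-butyl group, and the sequence comes back at 20.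

**Step 7.** Ipso protonation at C6 with loss of the sulfonic acid group, or alkylation of C8 by the tert-butyl cation, may compete with simple ether cleavage. Fallback by change of order: it sets out from 17, where the ring is deactivated and the C–S bond cannot be lost by protonation. CF3CO2H in CH2Cl2 gives methyl 3-{[5,7-dihydroxy-2-(4-methoxyphenyl)-4-oxo-4H-chromen-6-yl]sulfonyl}propanoate F8. DBU (3 equiv) and then H2O2, as in step 6, give through 1,8-diazabicyclo[5.4.0]undec-7-enium 5,7-dihydroxy-2-(4-methoxyphenyl)-4-oxo-4H-chromene-6-sulfinate F9 the salt 1,8-diazabicyclo[5.4.0]undec-7-enium 5,7-dihydroxy-2-(4-methoxyphenyl)-4-oxo-4H-chromene-6-sulfonate F10. The H+ resin alone then comes back at 20, with no exposure of the sulfonic acid to strong acid.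

## Further compounds

F1 | step 4 | methyl 3-sulfanylpropanoate | COC(=O)CCS
F2 | step 4 | 5,7-dihydroxy-4'-methoxyflavone (acacetin) | COc1ccc(-c2cc(=O)c3c(O)cc(O)cc3o2)cc1
F3 | step 4 | 7-tert-butoxy-5-hydroxy-2-(4-methoxyphenyl)-4H-chromen-4-one | COc1ccc(-c2cc(=O)c3c(O)cc(OC(C)(C)C)cc3o2)cc1
F4 | step 4 | 7-tert-butoxy-5-hydroxy-6-iodo-2-(4-methoxyphenyl)-4H-chromen-4-one | COc1ccc(-c2cc(=O)c3c(O)c(I)c(OC(C)(C)C)cc3o2)cc1
F5 | step 3 | lithium 2-tert-butoxyethyne-1-thiolate | [Li+].[S-]C#COC(C)(C)C
F6 | step 2 | 6-(4-methoxyphenyl)-4-oxo-4H-pyran-2-carboxylic isobutyl carbonic anhydride | CC(C)COC(=O)OC(=O)c1cc(=O)cc(-c2ccc(OC)cc2)o1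
F7 | step 6 | 7-tert-butoxy-5-hydroxy-2-(4-methoxyphenyl)-6-sulfanyl-4H-chromen-4-one | COc1ccc(-c2cc(=O)c3c(O)c(S)c(OC(C)(C)C)cc3o2)cc1
F8 | step 7 | methyl 3-{[5,7-dihydroxy-2-(4-methoxyphenyl)-4-oxo-4H-chromen-6-yl]sulfonyl}propanoate | COC(=O)CCS(=O)(=O)c1c(O)c2c(=O)cc(-c3ccc(OC)cc3)oc2cc1O
F9 | step 7 | 1,8-diazabicyclo[5.4.0]undec-7-enium 5,7-dihydroxy-2-(4-methoxyphenyl)-4-oxo-4H-chromene-6-sulfinate | [O-]S(=O)c1c(O)c2c(=O)cc(-c3ccc(OC)cc3)oc2cc1O.C1CCC2=[NH+]CCCN2CC1
F10 | step 7 | 1,8-diazabicyclo[5.4.0]undec-7-enium 5,7-dihydroxy-2-(4-methoxyphenyl)-4-oxo-4H-chromene-6-sulfonate | [O-]S(=O)(=O)c1c(O)c2c(=O)cc(-c3ccc(OC)cc3)oc2cc1O.C1CCC2=[NH+]CCCN2CC1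
A1 | alternative 1 | (2Z)-3-{4-[(2,2-dimethylpropoxy)sulfonyl]-3,5-di(propan-2-yloxy)phenoxy}-3-(4-methoxyphenyl)prop-2-enoic acid | COc1ccc(/C(Oc2cc(OC(C)C)c(S(=O)(=O)OCC(C)(C)C)c(OC(C)C)c2)=C/C(=O)O)cc1
A2 | alternative 1 | neopentyl 5,7-diisopropoxy-2-(4-methoxyphenyl)-4-oxo-4H-chromene-6-sulfonate | COc1ccc(-c2cc(=O)c3c(OC(C)C)c(S(=O)(=O)OCC(C)(C)C)c(OC(C)C)cc3o2)cc1
A3 | alternative 2 | methyl 2-(2-methoxy-2-oxoethyl)-6-(4-methoxyphenyl)-4-oxo-4H-pyran-3-carboxylate | COC(=O)Cc1oc(-c2ccc(OC)cc2)cc(=O)c1C(=O)OC
A4 | alternative 2 | neopentyl methanesulfonate | CS(=O)(=O)OCC(C)(C)C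
A5 | alternative 2 | neopentyl 5,7-dihydroxy-2-(4-methoxyphenyl)-4-oxo-4H-chromene-6-sulfonate | COc1ccc(-c2cc(=O)c3c(O)c(S(=O)(=O)OCC(C)(C)C)c(O)cc3o2)cc1
A6 | alternative 3 | neopentyl 5,7-difluoro-2-(4-methoxyphenyl)-4-oxo-4H-chromene-6-sulfonate | COc1ccc(-c2cc(=O)c3c(F)c(S(=O)(=O)OCC(C)(C)C)c(F)cc3o2)cc1
A7 | alternative 3 | neopentyl 5,7-bis(benzyloxy)-2-(4-methoxyphenyl)-4-oxo-4H-chromene-6-sulfonate | COc1ccc(-c2cc(=O)c3c(OCc4ccccc4)c(S(=O)(=O)OCC(C)(C)C)c(OCc4ccccc4)cc3o2)cc1
A8 | alternative 3 | sodium benzyloxide | [Na+].[O-]Cc1ccccc1
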